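**Retrosynthetic overview**

1. The strategy rests on the hexasubstituted acylphloroglucinol ring, whose carbons run C(acyl)–C(OH)–C(CH2–catechin C8)–C(OH)–C(CH3)–C(OCH3). Of its three alternating oxygens, only the one between the acyl-bearing and the methyl-bearing carbon is a methyl ether.
2. Last disconnection: the five O-benzyl ethers of the flavan unit (global hydrogenolysis).
3. Key disconnection: the ring bonds C(acyl)–C(OH) and C(CH3)–C(OCH3). A 1-methoxy-1,3-bis(silyloxy)penta-1,3-diene supplies four ring carbons, both phenols, the methyl and the CH2-catechin arm. (R)-1-Methoxy-4-methylhex-1-yn-3-one supplies two ring carbons, the only OMe and the (R)-acyl chain.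
4. The diene comes from a 2-(arylmethyl) β-ketoester, made from penta-O-benzylcatechin-8-carbaldehyde and methyl 3-oxopentanoate; the aldehyde comes from (+)-catechin by benzylation, C8 bromination and Br–Li exchange/DMF. The ynone comes from the Weinreb amide of (R)-2-methylbutanoic acid and lithium methoxyacetylide.
5. Ring order: the flavan A, B and C rings and both flavan stereocentres are taken intact from (+)-catechin; the acylphloroglucinol ring is the only ring formed, in step 10.

Key step: step 10

Remark: compounds 10–14 and 22 are carried as mixtures of alkene isomers or epimers at centres that become sp2 in 24, so their configuration has no consequence for the target.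

**Route**

Step 1
Reactants: 1 (+)-catechin
Product: 2 5,7,3',4'-tetra-O-benzyl-(+)-catechin
Conditions: BnBr (4.4 equiv), K2CO3 (5 equiv), DMF, 0 °C → rt, Ar
Reagents that add atoms: benzyl bromide, BrCc1ccccc1
Why: Williamson etherification; carbonate deprotonates only the four phenols and leaves the secondary alcohol, and the low temperature under argon should limit C-benzylation and C2 epimerisation.

Step 2
Reactants: 2 5,7,3',4'-tetra-O-benzyl-(+)-catechin
Product: 4 3,5,7,3',4'-penta-O-benzyl-(+)-catechin, via sodium C3-alkoxide 3 (not isolated)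
Conditions: NaH (1.5 equiv), DMF, 0 °C; BnBr (1.3 equiv), 0 °C → rt
Reagents that add atoms: benzyl bromide, BrCc1ccccc1
Why: Williamson etherification of the secondary alkoxide; with all phenols capped there is no pathway for epimerisation at C2 or C3.

Step 3
Reactants: 4 3,5,7,3',4'-penta-O-benzyl-(+)-catechin
Product: 5 8-bromo-penta-O-benzylcatechin
Conditions: NBS (1.0 equiv), CH2Cl2, −78 → 0 °C
Reagents that add atoms: N-bromosuccinimide, O=C1CCC(=O)N1Br
Why: Electrophilic aromatic bromination; in 5,7-dialkoxyflavans C8 is the more nucleophilic free A-ring position, and one equivalent of NBS at low temperature should give the 8-bromide selectively.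

Step 4
Reactants: 5 8-bromo-penta-O-benzylcatechin
Product: 8 penta-O-benzylcatechin-8-carbaldehyde, via 8-lithio-penta-O-benzylcatechin 6 (not isolated), via lithium hemiaminal alkoxide 7 (not isolated)
Conditions: n-BuLi (1.1 equiv), THF, −78 °C; DMF (3 equiv), −78 → 0 °C; AcOH quench
Reagents that add atoms: N,N-dimethylformamide, CN(C)C=O
Why: Bromine–lithium exchange is faster at −78 °C than deprotonation of any benzylic C–H, and the aryllithium is formylated by DMF (Bouveault-type formylation), the hemiaminal alkoxide releasing the aldehyde on quench.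

Step 5
Reactants: 8 penta-O-benzylcatechin-8-carbaldehyde; 9 methyl 3-oxopentanoate
Product: 11 methyl 3-oxo-2-[(penta-O-benzylcatechin-8-yl)methyl]pentanoate, via Knoevenagel alkylidene 10 (not isolated)
Conditions: 9 (1.5 equiv), piperidine (20 mol %), AcOH (20 mol %), 4 Å MS, PhMe, 70 °C; then Hantzsch ester (1.5 equiv), SiO2, 70 °C
Reagents that add atoms: none
Why: Knoevenagel condensation through the piperidinium iminium ion of the hindered aldehyde, then conjugate transfer hydrogenation of the doubly activated alkene by the Hantzsch ester (reductive Knoevenagel); the new α-centre is uncontrolled and is removed by enolisation in step 6.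

Step 6
Reactants: 11 methyl 3-oxo-2-[(penta-O-benzylcatechin-8-yl)methyl]pentanoate
Product: 12 methyl 2-[(penta-O-benzylcatechin-8-yl)methyl]-3-(trimethylsilyloxy)pent-2-enoate
Conditions: TMSCl (1.5 equiv), Et3N (1.6 equiv), PhMe, rt, 48 h; filtration under Ar
Reagents that add atoms: chlorotrimethylsilane, C[Si](C)(C)Cl
Why: Soft enolisation and O-silylation of a β-ketoester, the standard first stage in the preparation of 1,3-bis(silyloxy)dienes, which tolerates a 2-alkyl substituent.

Step 7
Reactants: 12 methyl 2-[(penta-O-benzylcatechin-8-yl)methyl]-3-(trimethylsilyloxy)pent-2-enoate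
Product: 14 (3Z)-1-methoxy-1,3-bis(trimethylsilyloxy)-2-[(penta-O-benzylcatechin-8-yl)methyl]penta-1,3-diene, via lithium dienolate 13 (not isolated)
Conditions: LDA (1.3 equiv), THF, −78 °C; TMSCl (1.5 equiv), −78 → 20 °C; hexane, filtration under Ar, used crude
Reagents that add atoms: chlorotrimethylsilane, C[Si](C)(C)Cl
Why: Kinetic γ-deprotonation of the silyloxy enoate gives the extended ester dienolate, which is O-silylated to the mixed methyl silyl ketene acetal; the arylmethyl CH2 is not conjugated to the ester and the flavan centres are remote, so neither should be touched.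

Step 8
Reactants: 15 (R)-2-methylbutanoic acid
Product: 17 (R)-N-methoxy-N,2-dimethylbutanamide, via acyl imidazole 16 (not isolated)
Conditions: CDI (1.1 equiv), CH2Cl2, 0 °C → rt; MeNHOMe·HCl (1.2 equiv), rt
Reagents that add atoms: N,O-dimethylhydroxylamine hydrochloride, CNOC.Cl
Why: Carbonyldiimidazole activation and aminolysis give the Weinreb amide without strong base or ketene-forming conditions, so the α-stereocentre should be retained.

Step 9
Reactants: 17 (R)-N-methoxy-N,2-dimethylbutanamide; 18 chloroacetaldehyde dimethyl acetal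
Product: 21 (R)-1-methoxy-4-methylhex-1-yn-3-one, via lithium methoxyacetylide 19 (not isolated), via lithium hemiaminal adduct 20 (not isolated)
Conditions: 18 (1.6 equiv), LiNEt2 (4.7 equiv, from n-BuLi/Et2NH), THF, 0 °C; then 17, −78 → −30 °C; AcOH, −78 °C, then pH 7 buffer
Reagents that add atoms: none
Why: Three equivalents of lithium amide per acetal effect double elimination and deprotonation to the alkoxyacetylide, which adds to the Weinreb amide (Weinreb ketone synthesis); the chelated tetrahedral adduct prevents over-addition and protects the α-CH, a slight deficit of base leaves no free amide to enolise 17, and the cold acid quench protonates the liberated amine before it can add to the ynone.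

Step 10
Reactants: 14 (3Z)-1-methoxy-1,3-bis(trimethylsilyloxy)-2-[(penta-O-benzylcatechin-8-yl)methyl]penta-1,3-diene; 21 (R)-1-methoxy-4-methylhex-1-yn-3-one
Product: 24 (R)-1-[2,4-dihydroxy-6-methoxy-5-methyl-3-(penta-O-benzylcatechin-8-ylmethyl)phenyl]-2-methylbutan-1-one, via cyclohexa-1,4-diene cycloadduct 22 (not isolated), via bis(trimethylsilyl) aryl ether 23 (not isolated)
Conditions: 21 (2.5 equiv), PhMe (1 M in 14), 80 °C, sealed tube, Ar; then 1 M aq. HCl, THF, 0 °C → rt
Reagents that add atoms: none
Why: Proposed new method: diene 14 is nucleophilic at C4 and ynone 21 is electrophilic at its methoxy-bearing β-carbon, so they should combine in a normal-electron-demand [4+2] cycloaddition that forms C4–Cβ and C1–Cα, either concerted and asynchronous or stepwise by vinylogous Mukaiyama–Michael addition followed by closure of the allenolate α-carbon onto the silyloxy-oxocarbenium carbon C1 (6-(enolexo)-exo-trig), giving the six-membered carbocycle 22. Adduct 22 carries a bis-allylic mixed ketal at C1 and a doubly activated hydrogen at C4, so 1,4-elimination of methanol should give arene 23, whose two aryl silyl ethers are cleaved by dilute acid to 24. The closest known reaction type is the thermal Diels–Alder/aromatisation of 1-alkoxy-1,3-bis(silyloxy)butadienes with alkynoates and alkynones to give resorcinols; new here are the 2,4-disubstituted diene and the β-alkoxy ynone, which together give a hexasubstituted ring. The step needs regioselectivity (diene C4 to the OMe-bearing alkyne carbon), which the matched polarisation of both partners secures, and periselectivity over attack of C2 on the ketone, which the absence of Lewis acid and the full substitution of C2 secure; it also needs loss of the methoxy rather than the silyloxy group from the C1 ketal, which is the normal behaviour of mixed methyl silyl ketene acetal dienes. No stereocentre is created in 24, because the sp3 centres of 22 vanish on aromatisation, and the (R)-acyl centre and the flavan centres see only neutral heat and cold dilute acid. The (3Z) diene has its methyl outside in the s-cis conformer, and a methyl ynol ether cannot undergo the retro-ene loss of alkene that limits ethoxy- and tert-butoxyalkynes on heating.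

Step 11
Reactants: 24 (R)-1-[2,4-dihydroxy-6-methoxy-5-methyl-3-(penta-O-benzylcatechin-8-ylmethyl)phenyl]-2-methylbutan-1-one
Product: 25 target CNP0299940.2
Conditions: H2 (1 atm), 20% Pd(OH)2/C, THF/MeOH (1:1), rt, then filtration under Ar
Reagents that add atoms: none
Why: Hydrogenolysis of the five benzyl ethers; the chelated, fully ortho-substituted aryl ketone, the diarylmethane bridge and the flavan C2–O bond should be inert at 1 atm and room temperature, and no stereocentre is touched.

**Compound list**

1 | (+)-catechin, (2R,3S) | O[C@H]1Cc2c(O)cc(O)cc2O[C@@H]1c1ccc(O)c(O)c1 | starting material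
2 | 5,7,3',4'-tetra-O-benzyl-(+)-catechin | c1c(OCc2ccccc2)cc(OCc2ccccc2)c2c1O[C@H](c1ccc(OCc3ccccc3)c(OCc3ccccc3)c1)[C@@H](O)C2 | intermediate
3 | sodium C3-alkoxide of 2 | c1c(OCc2ccccc2)cc(OCc2ccccc2)c2c1O[C@H](c1ccc(OCc3ccccc3)c(OCc3ccccc3)c1)[C@@H]([O-])C2.[Na+] | intermediate (not isolated)
4 | 3,5,7,3',4'-penta-O-benzyl-(+)-catechin | c1c(OCc2ccccc2)cc(OCc2ccccc2)c2c1O[C@H](c1ccc(OCc3ccccc3)c(OCc3ccccc3)c1)[C@@H](OCc1ccccc1)C2 | intermediate
5 | 8-bromo-penta-O-benzylcatechin | Brc1c(OCc2ccccc2)cc(OCc2ccccc2)c2c1O[C@H](c1ccc(OCc3ccccc3)c(OCc3ccccc3)c1)[C@@H](OCc1ccccc1)C2 | intermediate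
6 | 8-lithio-penta-O-benzylcatechin | [Li]c1c(OCc2ccccc2)cc(OCc2ccccc2)c2c1O[C@H](c1ccc(OCc3ccccc3)c(OCc3ccccc3)c1)[C@@H](OCc1ccccc1)C2 | intermediate (not isolated)
7 | lithium hemiaminal alkoxide from 6 and DMF (epimers at the carbinol carbon) | CN(C)C([O-])c1c(OCc2ccccc2)cc(OCc2ccccc2)c2c1O[C@H](c1ccc(OCc3ccccc3)c(OCc3ccccc3)c1)[C@@H](OCc1ccccc1)C2.[Li+] | intermediate (not isolated)
8 | penta-O-benzylcatechin-8-carbaldehyde | O=Cc1c(OCc2ccccc2)cc(OCc2ccccc2)c2c1O[C@H](c1ccc(OCc3ccccc3)c(OCc3ccccc3)c1)[C@@H](OCc1ccccc1)C2 | intermediate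
9 | methyl 3-oxopentanoate | CCC(=O)CC(=O)OC | starting material
10 | methyl 3-oxo-2-[(penta-O-benzylcatechin-8-yl)methylidene]pentanoate (E/Z mixture) | CCC(=O)C(=Cc1c(OCc2ccccc2)cc(OCc2ccccc2)c2c1O[C@H](c1ccc(OCc3ccccc3)c(OCc3ccccc3)c1)[C@@H](OCc1ccccc1)C2)C(=O)OC | intermediate (not isolated)
11 | methyl 3-oxo-2-[(penta-O-benzylcatechin-8-yl)methyl]pentanoate (epimers at C2 of the ester) | CCC(=O)C(Cc1c(OCc2ccccc2)cc(OCc2ccccc2)c2c1O[C@H](c1ccc(OCc3ccccc3)c(OCc3ccccc3)c1)[C@@H](OCc1ccccc1)C2)C(=O)OC | intermediate
12 | methyl 2-[(penta-O-benzylcatechin-8-yl)methyl]-3-(trimethylsilyloxy)pent-2-enoate (E/Z mixture) | CCC(O[Si](C)(C)C)=C(Cc1c(OCc2ccccc2)cc(OCc2ccccc2)c2c1O[C@H](c1ccc(OCc3ccccc3)c(OCc3ccccc3)c1)[C@@H](OCc1ccccc1)C2)C(=O)OC | intermediate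
13 | lithium dienolate of 12 | C/C=C(\O[Si](C)(C)C)C(Cc1c(OCc2ccccc2)cc(OCc2ccccc2)c2c1O[C@H](c1ccc(OCc3ccccc3)c(OCc3ccccc3)c1)[C@@H](OCc1ccccc1)C2)=C(OC)[O-].[Li+] | intermediate (not isolated)
14 | (3Z)-1-methoxy-1,3-bis(trimethylsilyloxy)-2-[(penta-O-benzylcatechin-8-yl)methyl]penta-1,3-diene | C/C=C(\O[Si](C)(C)C)C(Cc1c(OCc2ccccc2)cc(OCc2ccccc2)c2c1O[C@H](c1ccc(OCc3ccccc3)c(OCc3ccccc3)c1)[C@@H](OCc1ccccc1)C2)=C(OC)O[Si](C)(C)C | intermediate (key-step precursor)
15 | (R)-2-methylbutanoic acid | CC[C@@H](C)C(=O)O | starting material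
16 | (R)-1-(imidazol-1-yl)-2-methylbutan-1-one | CC[C@@H](C)C(=O)n1ccnc1 | intermediate (not isolated)
17 | (R)-N-methoxy-N,2-dimethylbutanamide | CC[C@@H](C)C(=O)N(C)OC | intermediate
18 | chloroacetaldehyde dimethyl acetal | COC(CCl)OC | starting material
19 | lithium methoxyacetylide | [Li]C#COC | intermediate (not isolated)
20 | lithium hemiaminal adduct of 19 and 17 | CC[C@@H](C)C([O-])(C#COC)N(C)OC.[Li+] | intermediate (not isolated)
21 | (R)-1-methoxy-4-methylhex-1-yn-3-one | CC[C@@H](C)C(=O)C#COC | intermediate (key-step precursor)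
22 | cyclohexa-1,4-diene cycloadduct of 14 and 21 (diastereomer mixture at the two ring sp3 carbons) | CC[C@@H](C)C(=O)C1=C(OC)C(C)C(O[Si](C)(C)C)=C(Cc2c(OCc3ccccc3)cc(OCc3ccccc3)c3c2O[C@H](c2ccc(OCc4ccccc4)c(OCc4ccccc4)c2)[C@@H](OCc2ccccc2)C3)C1(OC)O[Si](C)(C)C | intermediate (not isolated)
23 | bis(trimethylsilyl) ether of 24 | CC[C@@H](C)C(=O)c1c(O[Si](C)(C)C)c(Cc2c(OCc3ccccc3)cc(OCc3ccccc3)c3c2O[C@H](c2ccc(OCc4ccccc4)c(OCc4ccccc4)c2)[C@@H](OCc2ccccc2)C3)c(O[Si](C)(C)C)c(C)c1OC | intermediate (not isolated)
24 | (R)-1-[2,4-dihydroxy-6-methoxy-5-methyl-3-(penta-O-benzylcatechin-8-ylmethyl)phenyl]-2-methylbutan-1-one | CC[C@@H](C)C(=O)c1c(O)c(Cc2c(OCc3ccccc3)cc(OCc3ccccc3)c3c2O[C@H](c2ccc(OCc4ccccc4)c(OCc4ccccc4)c2)[C@@H](OCc2ccccc2)C3)c(O)c(C)c1OC | intermediate (key-step product)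
25 | (R)-1-[3-{[(2R,3S)-2-(3,4-dihydroxyphenyl)-3,5,7-trihydroxychroman-8-yl]methyl}-2,4-dihydroxy-6-methoxy-5-methylphenyl]-2-methylbutan-1-one (CNP0299940.2) | CC[C@@H](C)C(=O)c1c(O)c(Cc2c(O)cc(O)c3c2O[C@H](c2ccc(O)c(O)c2)[C@@H](O)C3)c(O)c(C)c1OC | target

**Totals**

Total step count: 11. Longest linear sequence: 9 steps (steps 1–7, 10, 11); steps 8–9 form the two-step side branch to the ynone.

**Steps most likely to fail**

1. Step 10 (proposed new method). Both new bonds join fully substituted carbons, so the cycloaddition may be slower than protodesilylation or silyl migration of the diene. The diene may instead attack the ketone carbonyl, or the vinylogous methyl ether of the adduct may hydrolyse before aromatisation.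
   Fallback (known chemistry), setting out from 8 and 15 and returning at 24: the ring is assembled classically and the methylene bridge is closed by Friedel–Crafts benzylation. Aldehyde 8 is reduced with NaBH4 (THF/MeOH, 0 °C) to 8-(hydroxymethyl)penta-O-benzylcatechin F1. Acid 15 is converted with oxalyl chloride and catalytic DMF into (R)-2-methylbutanoyl chloride F2, which C-acylates commercial 2,4,6-trihydroxytoluene (Cc1c(O)cc(O)cc1O; AlCl3, PhNO2/CH2Cl2, 0 °C → rt) to (R)-1-(2,4,6-trihydroxy-3-methylphenyl)-2-methylbutan-1-one F3. MOMCl/i-Pr2NEt (2.1 equiv) should protect the para hydroxyl and the less hindered ortho hydroxyl to give (R)-1-[2-hydroxy-4,6-bis(methoxymethoxy)-3-methylphenyl]-2-methylbutan-1-one F4, any regioisomer being removed by chromatography. The remaining chelated hydroxyl between acyl and methyl is methylated (MeI, K2CO3, acetone, 40 °C) to (R)-1-[2-methoxy-4,6-bis(methoxymethoxy)-3-methylphenyl]-2-methylbutan-1-one F5, and HCl/MeOH removes the acetals to give (R)-1-(4,6-dihydroxy-2-methoxy-3-methylphenyl)-2-methylbutan-1-one F6. With catalytic TsOH in CH2Cl2 at −20 °C, F1 ionises to a 2,4,6-trioxygenated benzyl cation that should be captured by the only free ring position of F6 (used in excess), giving 24.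

2. Step 9. The push–pull alkyne may take up the liberated N,O-dimethylhydroxylamine or water during quench and chromatography, and residual amide base may enolise the α-centre.
   Fallback, setting out from 17 and returning at 21: the ketone is reached by aldehyde addition and oxidation, so that no amine is released next to the ynone. Amide 17 is reduced with DIBAL-H (THF, −78 °C) to (R)-2-methylbutanal F7, which is kept cold in solution. F7 is added to 19 (generated from 18 as in step 9) to give (4R)-1-methoxy-4-methylhex-1-yn-3-ol F8 as a carbinol epimer mixture. Oxidation with activated MnO2 in CH2Cl2 (neutral, filtered through Celite) should give 21.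

3. Step 5. Condensation of the di-ortho-alkoxy, electron-rich aldehyde may be slow, and hydride transfer to the weakly electrophilic alkylidene may be slow, so that the Hantzsch ester is consumed unproductively or a second ketoester adds to the alkylidene.
   Fallback, setting out from 8 and returning at 11: the side chain is built by olefination and Claisen-type acylation. Horner–Wadsworth–Emmons reaction of 8 with trimethyl phosphonoacetate (NaH, THF, 0 °C → rt) should give methyl (E)-3-(penta-O-benzylcatechin-8-yl)prop-2-enoate F9. Conjugate reduction with Mg in MeOH/THF gives methyl 3-(penta-O-benzylcatechin-8-yl)propanoate F10. Its lithium enolate (LDA, 2.1 equiv, THF, −78 °C) is acylated with N-methoxy-N-methylpropanamide to give 11.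

**Further compounds**

F1 | step 10 | 8-(hydroxymethyl)penta-O-benzylcatechin | OCc1c(OCc2ccccc2)cc(OCc2ccccc2)c2c1O[C@H](c1ccc(OCc3ccccc3)c(OCc3ccccc3)c1)[C@@H](OCc1ccccc1)C2
F2 | step 10 | (R)-2-methylbutanoyl chloride | CC[C@@H](C)C(=O)Cl
F3 | step 10 | (R)-1-(2,4,6-trihydroxy-3-methylphenyl)-2-methylbutan-1-one | CC[C@@H](C)C(=O)c1c(O)cc(O)c(C)c1O
F4 | step 10 | (R)-1-[2-hydroxy-4,6-bis(methoxymethoxy)-3-methylphenyl]-2-methylbutan-1-one | CC[C@@H](C)C(=O)c1c(OCOC)cc(OCOC)c(C)c1O
F5 | step 10 | (R)-1-[2-methoxy-4,6-bis(methoxymethoxy)-3-methylphenyl]-2-methylbutan-1-one | CC[C@@H](C)C(=O)c1c(OCOC)cc(OCOC)c(C)c1OC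
F6 | step 10 | (R)-1-(4,6-dihydroxy-2-methoxy-3-methylphenyl)-2-methylbutan-1-one | CC[C@@H](C)C(=O)c1c(O)cc(O)c(C)c1OC
F7 | step 9 | (R)-2-methylbutanal | CC[C@@H](C)C=O
F8 | step 9 | (4R)-1-methoxy-4-methylhex-1-yn-3-ol (carbinol epimers) | CC[C@@H](C)C(O)C#COC
F9 | step 5 | methyl (E)-3-(penta-O-benzylcatechin-8-yl)prop-2-enoate | COC(=O)/C=C/c1c(OCc2ccccc2)cc(OCc2ccccc2)c2c1O[C@H](c1ccc(OCc3ccccc3)c(OCc3ccccc3)c1)[C@@H](OCc1ccccc1)C2
F10 | step 5 | methyl 3-(penta-O-benzylcatechin-8-yl)propanoate | COC(=O)CCc1c(OCc2ccccc2)cc(OCc2ccccc2)c2c1O[C@H](c1ccc(OCc3ccccc3)c(OCc3ccccc3)c1)[C@@H](OCc1ccccc1)C2
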